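**Assumption:** the target has no stereocentre and is achiral, so there is no enantiomer to control; the route gives the single compound drawn.

**Retrosynthetic overview**
1. No ring is built: rings A, B and C are all bought as orcinol-type benzenes. The target comes from its ring C di-O-benzyl ether by hydrogenolysis.
2. Key disconnection: the aryl–C(=O) bond of ring B, cut together with the B–A ester oxygen, gives a ring C–ring B aryl iodide + CO + the ring A phenol. CO plus aryloxide on palladium serves as an aryloxycarbonyl anion equivalent, so an aryl iodide carbon and a carboxyl carbon, both electrophilic by nature, are joined.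
3. The ring A phenol (methyl 4-hydroxy-2-methoxy-6-methylbenzoate) comes from the same iodophenol + CO + MeOH; the iodophenol comes from para-iodination of 3-methoxy-5-methylphenol.
4. The ring C–ring B iodide comes from ordinary O-acylation of the iodophenol with 2,4-bis(benzyloxy)-6-methylbenzoyl chloride; the acid comes from orcinaldehyde (benzylation, Pinnick oxidation).
5. Order of assembly: iodophenol → ring A ester; ring C acid → C–B ester → carbonylative B–A coupling → debenzylation.

**Route**

Step 1
Reactants: 1 3-methoxy-5-methylphenol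
Product: 2 4-iodo-3-methoxy-5-methylphenol
Conditions: NIS (1.05 equiv), TsOH·H2O (10 mol %), MeCN, 0 °C to rt, dark
Reagents that add atoms: N-iodosuccinimide, O=C1CCC(=O)N1I
Why: Electrophilic aromatic iodination with acid-activated NIS is para-selective for free phenols and OH is the strongest director, so iodine should enter C4 between OMe and Me (the future carboxyl carbon), with minor ortho isomers removed by chromatography.

Step 2
Reactants: 2 4-iodo-3-methoxy-5-methylphenol
Product: 3 methyl 4-hydroxy-2-methoxy-6-methylbenzoate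
Conditions: CO (1 atm), Pd(OAc)2 (5 mol %), Xantphos (6 mol %), NEt3 (2 equiv), MeOH/DMF 1:1, 70 °C
Reagents that add atoms: carbon monoxide, [C-]#[O+]; methanol, CO
Why: Heck-type methoxycarbonylation (oxidative addition of the aryl iodide to zerovalent palladium, CO insertion, methanolysis of the acyl–palladium species) delivers CO/methanol as a methoxycarbonyl anion equivalent to the electrophilic iodide carbon, and the large excess of MeOH outcompetes the free phenol as nucleophile.

Step 3
Reactants: 4 2,4-dihydroxy-6-methylbenzaldehyde (orcinaldehyde)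
Product: 5 2,4-bis(benzyloxy)-6-methylbenzaldehyde
Conditions: BnBr (2.4 equiv), K2CO3 (3 equiv), DMF, 60 °C
Reagents that add atoms: benzyl bromide, BrCc1ccccc1
Why: Williamson ether synthesis; excess reagent and heating also alkylate the hydrogen-bonded 2-OH.

Step 4
Reactants: 5 2,4-bis(benzyloxy)-6-methylbenzaldehyde
Product: 6 2,4-bis(benzyloxy)-6-methylbenzoic acid
Conditions: NaClO2 (3 equiv), NaH2PO4 (3 equiv), 2-methyl-2-butene (10 equiv), t-BuOH/THF/H2O, 0 °C to rt
Reagents that add atoms: sodium chlorite, [Na+].[O-]Cl=O
Why: Pinnick oxidation converts the hindered aldehyde to the acid under mildly acidic conditions, while 2-methyl-2-butene traps HOCl so the electron-rich ring is not chlorinated.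

Step 5
Reactants: 6 2,4-bis(benzyloxy)-6-methylbenzoic acid; 2 4-iodo-3-methoxy-5-methylphenol
Product: 8 4-iodo-3-methoxy-5-methylphenyl 2,4-bis(benzyloxy)-6-methylbenzoate, via acid chloride 7 (not isolated)
Conditions: (COCl)2 (1.5 equiv), DMF (cat.), CH2Cl2, 0 °C to rt, evaporate; then 2 (1.0 equiv), NEt3 (2 equiv), DMAP (10 mol %), CH2Cl2, 0 °C to rt
Reagents that add atoms: none
Why: Acid chloride formation followed by DMAP-catalysed O-acylation of the phenol (nucleophilic acyl-transfer catalysis) overcomes the two ortho substituents of the acid, and the aryl iodide is inert under these conditions.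

Step 6
Reactants: 8 4-iodo-3-methoxy-5-methylphenyl 2,4-bis(benzyloxy)-6-methylbenzoate; 3 methyl 4-hydroxy-2-methoxy-6-methylbenzoate
Product: 9 methyl 4-[(4-{[2,4-bis(benzyloxy)-6-methylbenzoyl]oxy}-2-methoxy-6-methylbenzoyl)oxy]-2-methoxy-6-methylbenzoate
Conditions: 3 (1.3 equiv), CO (1 atm), Pd(OAc)2 (5 mol %), Xantphos (7.5 mol %), NEt3 (2.5 equiv), toluene, 90 °C
Reagents that add atoms: carbon monoxide, [C-]#[O+]
Why: In this palladium-catalysed aryloxycarbonylation (Heck carbonylation) the aryl iodide adds to zerovalent palladium, CO inserts (helped by the two ortho groups) and the phenoxide of 3 closes the ester, so CO plus aryloxide acts as an aryloxycarbonyl anion equivalent (ArO–C(=O)–Pd, a d1 carboxyl donor) that joins the electrophilic iodide carbon of ring B to a carboxyl carbon that is itself electrophilic by nature, forming the ring B aryl–carbonyl bond and the B–A depside ester in one operation while the hindered C–B ester and the benzyl ethers stay untouched.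

Step 7
Reactants: 9 methyl 4-[(4-{[2,4-bis(benzyloxy)-6-methylbenzoyl]oxy}-2-methoxy-6-methylbenzoyl)oxy]-2-methoxy-6-methylbenzoate
Product: 10 methyl 4-({4-[(2,4-dihydroxy-6-methylbenzoyl)oxy]-2-methoxy-6-methylbenzoyl}oxy)-2-methoxy-6-methylbenzoate (target)
Conditions: H2 (1 atm), Pd/C (10 wt % Pd), EtOAc, rt
Reagents that add atoms: none
Why: Catalytic hydrogenolysis removes both benzyl ethers, while aryl esters, the methyl ester and the aryl methyl ethers are inert; no stereocentre is involved.

**Compound list**
1 | 3-methoxy-5-methylphenol (orcinol monomethyl ether) | COc1cc(C)cc(O)c1 | starting material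
2 | 4-iodo-3-methoxy-5-methylphenol | COc1cc(O)cc(C)c1I | intermediate
3 | methyl 4-hydroxy-2-methoxy-6-methylbenzoate | COC(=O)c1c(C)cc(O)cc1OC | intermediate
4 | 2,4-dihydroxy-6-methylbenzaldehyde (orcinaldehyde) | Cc1cc(O)cc(O)c1C=O | starting material
5 | 2,4-bis(benzyloxy)-6-methylbenzaldehyde | Cc1cc(OCc2ccccc2)cc(OCc2ccccc2)c1C=O | intermediate
6 | 2,4-bis(benzyloxy)-6-methylbenzoic acid | Cc1cc(OCc2ccccc2)cc(OCc2ccccc2)c1C(=O)O | intermediate
7 | 2,4-bis(benzyloxy)-6-methylbenzoyl chloride (not isolated) | Cc1cc(OCc2ccccc2)cc(OCc2ccccc2)c1C(=O)Cl | intermediate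
8 | 4-iodo-3-methoxy-5-methylphenyl 2,4-bis(benzyloxy)-6-methylbenzoate | Cc1cc(OCc2ccccc2)cc(OCc2ccccc2)c1C(=O)Oc1cc(C)c(I)c(OC)c1 | intermediate
9 | methyl 4-[(4-{[2,4-bis(benzyloxy)-6-methylbenzoyl]oxy}-2-methoxy-6-methylbenzoyl)oxy]-2-methoxy-6-methylbenzoate | COC(=O)c1c(C)cc(OC(=O)c2c(C)cc(OC(=O)c3c(C)cc(OCc4ccccc4)cc3OCc3ccccc3)cc2OC)cc1OC | intermediate
10 | methyl 4-({4-[(2,4-dihydroxy-6-methylbenzoyl)oxy]-2-methoxy-6-methylbenzoyl}oxy)-2-methoxy-6-methylbenzoate | COC(=O)c1c(C)cc(OC(=O)c2c(C)cc(OC(=O)c3c(C)cc(O)cc3O)cc2OC)cc1OC | target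

**Totals**
Total step count: 7. Longest linear sequence: 5 steps (4 → 5 → 6 → 8 → 9 → 10).

**Three steps most likely to fail, with fallbacks**

- Step 6 (carbonylative depside coupling). The hindered acyl–palladium species may not be captured by the weakly nucleophilic phenoxide of 3, giving hydrodeiodination or ester scrambling instead. The fallback sets out from 8 and comes back at 9. The carbonylative C–C bond formation is kept, but water is the nucleophile (CO 1 atm, Pd(OAc)2, Xantphos, H2O, NEt3, dioxane, 80 °C), giving 4-{[2,4-bis(benzyloxy)-6-methylbenzoyl]oxy}-2-methoxy-6-methylbenzoic acid F1. This acid is then joined to 3 by the classical depside condensation with trifluoroacetic anhydride in toluene at rt. That condensation runs through 4-{[2,4-bis(benzyloxy)-6-methylbenzoyl]oxy}-2-methoxy-6-methylbenzoic trifluoroacetic anhydride F2, an acylium-like donor that tolerates the two ortho groups, and delivers 9.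

- Step 1 (regioselective iodination). Iodination ortho to OH (C6, para to OMe) or at C2 may compete and give isomers that are hard to separate. The fallback sets out from 1 and comes back at 2. It uses nitrosation, which is far more para-selective for phenols: NaNO2 in aqueous HCl at 0 °C gives 3-methoxy-5-methyl-4-nitrosophenol F3. Hydrogenation (H2, Pd/C, EtOH) gives 4-amino-3-methoxy-5-methylphenol F4. Diazotisation (NaNO2, HCl, 0 °C) gives 4-hydroxy-2-methoxy-6-methylbenzenediazonium chloride F5, which with KI gives 2 (Sandmeyer-type iodination).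

- Step 2 (methoxycarbonylation of the free iodophenol). The free phenol may compete as nucleophile (oligo-depsides), or the electron-rich, doubly ortho-substituted iodide may be sluggish. The fallback sets out from 2 and comes back at 3. n-BuLi (2.2 equiv, THF, −78 °C) deprotonates the phenol and effects iodine–lithium exchange. Quenching with excess methyl chloroformate gives methyl 2-methoxy-4-[(methoxycarbonyl)oxy]-6-methylbenzoate F6. K2CO3 in MeOH at 0 °C then cleaves only the aryl carbonate and releases 3.

**Further compounds**
F1 | step 6 | 4-{[2,4-bis(benzyloxy)-6-methylbenzoyl]oxy}-2-methoxy-6-methylbenzoic acid | COc1cc(OC(=O)c2c(C)cc(OCc3ccccc3)cc2OCc2ccccc2)cc(C)c1C(=O)O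
F2 | step 6 | 4-{[2,4-bis(benzyloxy)-6-methylbenzoyl]oxy}-2-methoxy-6-methylbenzoic trifluoroacetic anhydride | COc1cc(OC(=O)c2c(C)cc(OCc3ccccc3)cc2OCc2ccccc2)cc(C)c1C(=O)OC(=O)C(F)(F)F
F3 | step 1 | 3-methoxy-5-methyl-4-nitrosophenol | COc1cc(O)cc(C)c1N=O
F4 | step 1 | 4-amino-3-methoxy-5-methylphenol | COc1cc(O)cc(C)c1N
F5 | step 1 | 4-hydroxy-2-methoxy-6-methylbenzenediazonium chloride | COc1cc(O)cc(C)c1[N+]#N.[Cl-]
F6 | step 2 | methyl 2-methoxy-4-[(methoxycarbonyl)oxy]-6-methylbenzoate | COC(=O)Oc1cc(C)c(C(=O)OC)c(OC)c1
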